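## Assumptions
- The target SMILES is taken as drawn: trans-fused hydroazulene, 3R,3aS,4S,8aR by my CIP assignment, with the 4-hydroxybenzoate on the secondary alcohol C4 (azulene numbering).
- 3-Methylbut-3-enal (compound 2) is prepared fresh from isoprenol and used as a cold solution, because it isomerises easily to prenal.
- A Josiphos-type Cu catalyst is assumed to deliver the allyl group to the Si face of 3-methylcyclopent-2-enone. Step 2 is the least precedented step in the route.

## Retrosynthetic overview
1. Ferutinine is the 4-hydroxybenzoate of jaeschkeanadiol. The last step is a chemoselective acylation of the secondary C4–OH (an aryl-acetate-protected acid chloride is used, then the acetate is removed).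
2. The tertiary C3 carbinol comes from isopropyl-cerium adding to a hydroazulen-3-one from the face anti to the angular methyl.
3. The seven-membered ring is closed last by ring-closing metathesis (RCM) of a cyclopentanone carrying an allyl group and a methallyl carbinol. This gives the trans-fused C1=C2 trisubstituted cycloheptene.
4. The cyclopentanone comes from a one-pot Cu-catalysed asymmetric conjugate allylation and aldol of 3-methylcyclopentenone with 3-methylbut-3-enal. This sets the quaternary carbon, C3a and C4 together.
5. Ring order: the five-membered ring is purchased, then the seven-membered ring is formed by RCM.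

## Route

**Step 1**
Reactants: 1, 3-methylbut-3-en-1-ol (isoprenol)
Product: 2, 3-methylbut-3-enal
Conditions: Dess–Martin periodinane, NaHCO3, CH2Cl2, 0 → 25 °C; cold solution used directly.
Reagents that add atoms: none
Why: Buffered Dess–Martin oxidation converts the primary alcohol to the aldehyde without isomerising the β,γ-alkene into conjugation.

**Step 2**
Reactants: 3, 3-methylcyclopent-2-en-1-one; 4, allylmagnesium chloride; 2, 3-methylbut-3-enal
Product: 5, (2S,3R)-2-[(1S)-1-hydroxy-3-methylbut-3-en-1-yl]-3-methyl-3-(prop-2-en-1-yl)cyclopentan-1-one
Conditions: CuBr·SMe2 (5 mol%), Josiphos-type ligand (6 mol%) of the handedness that gives (3R)-5, allylMgCl, MTBE, –78 °C; then 2, –78 → 0 °C; NH4Cl work-up.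
Reagents that add atoms: allylmagnesium chloride, C=CC[Mg]Cl (compound 4)
Why: In a Cu-catalysed asymmetric conjugate addition followed by aldol (tandem Michael–aldol), the ligand sets the (R) quaternary carbon by Si-face allyl delivery. The magnesium enolate forms only at C2, so the adjacent hindered position is functionalised without a regiochemistry problem. It is ring-locked E, so it adds through a Zimmerman–Traxler chair to give the anti aldol, from the face anti to the new allyl group. That puts the carbinol side chain trans to allyl and cis to the methyl, which is the trans-fusion geometry needed later.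

**Step 3**
Reactant: 5
Product: 6, (3aS,4S,8aR)-4-hydroxy-6,8a-dimethyl-1,2,4,5,8,8a-hexahydroazulen-3(3aH)-one
Conditions: Hoveyda–Grubbs II (8 mol%), toluene (0.005 M), 80 °C, 1,4-benzoquinone (10 mol%); ethylene is lost.
Reagents that add atoms: none
Why: RCM joins the allyl group and the 1,1-disubstituted methallyl alkene to form the C1=C2 trisubstituted cycloheptene and the trans-fused 5-7 system. No stereocentre is created or altered, and the free β-hydroxy ketone survives because Ru-carbene catalysts tolerate it.

**Step 4**
Reactants: 6; 7, isopropylmagnesium bromide
Product: 8, jaeschkeanadiol, (3R,3aS,4S,8aR)-6,8a-dimethyl-3-(propan-2-yl)-1,2,3,3a,4,5,8,8a-octahydroazulene-3,4-diol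
Conditions: anhydrous CeCl3 (4 equiv), iPrMgBr (4 equiv), THF, –78 → –40 °C; NH4Cl work-up.
Reagents that add atoms: isopropylmagnesium bromide, CC(C)[Mg]Br (compound 7)
Why: 1,2-Addition of an organocerium reagent avoids enolisation and reduction of the ketone. The isopropyl group is delivered from the α face, anti to the angular methyl and to the adjacent C4 substituent. This gives the tertiary OH cis to the methyl and iPr trans to it, as in the target.

**Step 5**
Reactants: 8; 9, 4-acetoxybenzoyl chloride
Product: 10, (3R,3aS,4S,8aR)-3-hydroxy-6,8a-dimethyl-3-(propan-2-yl)-octahydroazulen-4-yl 4-acetoxybenzoate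
Conditions: 9 (1.5 equiv), pyridine, DMAP (0.2 equiv), CH2Cl2, 0 → 25 °C.
Reagents that add atoms: 4-acetoxybenzoyl chloride, CC(=O)Oc1ccc(cc1)C(=O)Cl (compound 9)
Why: Nucleophilic acyl substitution acylates the secondary alcohol selectively over the hindered tertiary alcohol. The C4 configuration is retained because no bond to the stereocentre is broken. The acetate keeps the phenol from reacting with the acid chloride.

**Step 6**
Reactant: 10
Product: 11, ferutinine, (3R,3aS,4S,8aR)-3-hydroxy-6,8a-dimethyl-3-(propan-2-yl)-1,2,3,3a,4,5,8,8a-octahydroazulen-4-yl 4-hydroxybenzoate
Conditions: K2CO3 (0.3 equiv), MeOH, 0 °C, 30 min.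
Reagents that add atoms: none
Why: Methanolysis cleaves the aryl acetate much faster than the hindered secondary alkyl benzoate, leaving the ester and both alcohols intact.

## Compound list
1 | 3-methylbut-3-en-1-ol (isoprenol) | CC(=C)CCO | starting material
2 | 3-methylbut-3-enal | CC(=C)CC=O | intermediate
3 | 3-methylcyclopent-2-en-1-one | CC1=CC(=O)CC1 | starting material
4 | allylmagnesium chloride | C=CC[Mg]Cl | starting material (reagent)
5 | aldol adduct (2S,3R)-2-[(1S)-1-hydroxy-3-methylbut-3-enyl]-3-allyl-3-methylcyclopentanone | O=C1CC[C@](C)(CC=C)[C@H]1[C@@H](O)CC(C)=C | intermediate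
6 | (3aS,4S,8aR)-4-hydroxy-6,8a-dimethyl-hexahydroazulen-3-one | CC1=CC[C@@]2(C)CCC(=O)[C@@H]2[C@@H](O)C1 | intermediate
7 | isopropylmagnesium bromide | CC(C)[Mg]Br | starting material (reagent)
8 | jaeschkeanadiol | CC1=CC[C@@]2(C)CC[C@@](O)(C(C)C)[C@@H]2[C@@H](O)C1 | intermediate
9 | 4-acetoxybenzoyl chloride | CC(=O)Oc1ccc(cc1)C(=O)Cl | starting material (reagent)
10 | ferutinine 4-O-acetate | CC1=CC[C@@]2(C)CC[C@@](O)(C(C)C)[C@@H]2[C@@H](OC(=O)c2ccc(OC(C)=O)cc2)C1 | intermediate
11 | ferutinine | CC1=CC[C@@]2(C)CC[C@@](O)(C(C)C)[C@@H]2[C@@H](OC(=O)c2ccc(O)cc2)C1 | target

## Totals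
- Total steps: 6.
- Longest linear sequence: 6, counted through the isoprenol branch (1 → 2 → 5 → 6 → 8 → 10 → 11). It is 5 steps from enone 3.

## Three steps most likely to fail
1. **Step 2 (asymmetric allyl conjugate addition and aldol).** The allyl Grignard/Cu/ligand system is not established for this enone, and the facial selectivity is only weakly biased because the two substituents at the quaternary carbon are Me and allyl.
   Fallback: set the quaternary carbon by Pd/PHOX decarboxylative asymmetric allylation of allyl 1-methyl-2-oxocyclopentanecarboxylate. Then convert the 2-allyl-2-methylcyclopentanone to the cyclopentene carbaldehyde (enol triflate, Pd/CO formylation), add methallyl-MgCl, do the RCM, and install C3 oxygen and isopropyl by allylic-alcohol-directed epoxidation and reductive opening.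
2. **Step 3 (RCM to the trans-fused trisubstituted cycloheptene).** Forming a tri-substituted alkene with a 1,1-disubstituted partner on a hindered, trans-disposed diene may stall or give oligomers.
   Fallback: close the ring by an intramolecular Hosomi–Sakurai allylation, with an allylsilane on the C8a side chain and an aldehyde on C3a. This forms the C4–C5 bond and the C6=C7 alkene in one step.
3. **Step 4 (isopropyl addition to the hindered β-hydroxy ketone).** Enolisation, retro-aldol or epimerisation at C3a, or poor facial selectivity could each give the wrong product.
   Fallback: form the C3–C3a bond last instead. Cyclise an isopropyl ketone onto the C3a position of a seven-membered-ring precursor by an intramolecular aldol or SmI2 Reformatsky closure, so that no isopropyl nucleophile is added to a stereodefined cyclopentanone.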